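The runs were computed on assumed constants; the scatter is artificial.

The substrate charge stays at 20 mM from run to flask, so reagent is counted here in equivalents of that charge, and tetra adduct as a fraction of it.

| flask | substrate | reagent | remark | time |
|---|---|---|---|---|
| summer | 20 mM | 34 mM | run made earlier |  |
| winter | 20 mM | 110 mM | run made earlier |  |
| Thursday's | 20 mM | 30.0 mM |  | 80 min |
| Saturday's | 20 mM | 60.0 mM |  | 80 min |
| Wednesday's | 20 mM | 80.0 mM |  | 80 min |

| run | time / min | tetra adduct / % | first product / % |
|---|---|---|---|
| summer | 3.00 | 3 | 11 |
| summer | 8.00 | 1 | 6 |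
| summer | 15.0 | 2 | 1 |
| summer | 25.0 | 3 | 1 |
| summer | 30.0 | 4 | 1 |
| summer | 40.0 | 6 | 2 |
| summer | 60.0 | 1 | 0 |
| winter | 3.00 | 11 | 13 |
| winter | 8.00 | 25 | 0 |
| winter | 15.0 | 21 | 2 |
| winter | 25.0 | 22 | 2 |
| winter | 30.0 | 26 | 1 |
| winter | 40.0 | 22 | 0 |
| winter | 60.0 | 24 | 2 |

(each reading ± 2 percentage points)

- the earlier runs were read with a standard deviation of 2 percentage points

- final tetra adduct, as a percentage of the substrate charged, for each flask in turn (Thursday's, Saturday's, Wednesday's)

From 15.0 min on, the tetra adduct readings of both runs show no clear trend against their scatter of 2 points. Those readings average 3.20% in the summer run and 23.0% in the winter run. Between these two levels each further equivalent of reagent adds 5.2 points, and this marginal yield is the quantity frozen here.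

Taking 80 min as still on the level and stepping from the summer run, this reckoning, separate from the forecast, gives 2.16% for Thursday's flask, 9.97% for Saturday's and 15.2% for Wednesday's.

The forecast follows another rule, the odds of tetra adduct, which show “a tenfold change for a threefold change in reagent”. It says 2%, 9% and 14%, each below this reckoning.

The flasks give 3.28%, 10.9% and 15.8%, and the forecast holds within its margin.

    substrate + reagent → first product + by-product (k = 0.123 M⁻¹ s⁻¹)
    reagent + first product → double product + by-product (k = 0.182 M⁻¹ s⁻¹)
    reagent + double product → tris adduct + by-product (k = 0.141 M⁻¹ s⁻¹)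
    reagent + tris adduct ⇌ tetra adduct + by-product (K = 0.480, k = 0.348 M⁻¹ s⁻¹)
    reagent → decomposition product (k = 1.70 × 10⁻⁵ s⁻¹)
    substrate + first product → side product (k = 1.50 M⁻¹ s⁻¹)

Measured between the flasks, the marginal yield is 5.1 points from Thursday's to Saturday's and 4.9 points from Saturday's to Wednesday's, against the frozen 5.2 points. In Thursday's flask at 2.07 min, first product is lost with substrate to side product 3.7 times as fast as reagent carries it on to double product. Side product, which holds two substrate units and counts twice, stands after 80.0 min at 80.2% of the substrate charged in Thursday's flask and at 56.5% in Wednesday's.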